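The numbers in the tables are simulated for substances that don't exist, and the scatter is random.

1. Start from the epsilon run, whose solid substrate, free catalyst and second catalyst equal those of the asked flask and whose reagent stands at 0.070 M against 0.0350 M, and count every amount as a fraction of the solid substrate charged.

| setting | theta | beta | epsilon | flask |
|---|---|---|---|---|
| solid substrate | 0.050 M | 0.050 M | 0.050 M | 0.050 M |
| reagent | 0.035 M | 0.035 M | 0.070 M | 0.0350 M |
| free catalyst | 12 µM | 19 µM | 25 µM | 25 µM |
| second catalyst | 10 mM | 10 mM | 10 mM | 10 mM |
| remark | run made earlier | run made earlier | run made earlier |  |
| time |  |  |  | 6.0 d |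

| run | time / d | target / % |
|---|---|---|
| theta | 0.417 | 1 |
| theta | 0.833 | 0 |
| theta | 2.08 | 9 |
| theta | 5.00 | 27 |
| beta | 0.625 | 0 |
| beta | 1.67 | 8 |
| beta | 3.00 | 16 |
| beta | 5.00 | 30 |
| epsilon | 0.625 | 0 |
| epsilon | 1.67 | 7 |
| epsilon | 3.00 | 19 |
| epsilon | 5.00 | 38 |

(each reading ± 2 percentage points)

- solid substrate is a solid; its amount is given per volume of the solution
- on the list of suspects stand: reagent + second catalyst + intermediate -> second catalyst + target; starting material + free catalyst <-> free catalyst + intermediate; solid substrate <-> starting material; 2 free catalyst <-> resting dimer
- at the start none of the solid substrate is in solution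

- amount of target at 6.0 d, in percent of the solid substrate charged
- the change that raises the amount of target at 6.0 d, in percent of the solid substrate charged most ("none" if none brings more than 2 percentage points) (south-west / south / west / north / none)
- amount of target at 6.0 d, in percent of the solid substrate charged, after west

- south-west: doubling the dissolution coefficient of the solid substrate, all else as stated
- south: doubling the amount of free catalyst, all else as stated
- west: doubling the amount of reagent, all else as stated
- north: doubling the solubility of the solid substrate, all else as stated

2. Define the pace as the fraction of the charge turned into target per day on the straight stretch of a run, and read it in epsilon from 1.67 d to 5.00 d: 0.0931 d⁻¹.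

3. Test reagent first, since it is the setting that differs: beta's pace over the same span is 0.0661 d⁻¹, so from beta to epsilon the pace as read rose 1.41 times while free catalyst rose 1.32 times and reagent 2.00 times; treat reagent as a small error on the pace, and note that in the asked flask the reagent charge, the limiting reagent there, allows a ceiling of 70.0%.

4. Test the readings next: a scatter of 2 percentage points at each end shifts the pace by 0.00849 d⁻¹, which over 4.33 d shifts the answer by 3.7 points.

5. Then extend my line from epsilon's reading at 1.67 d to 6.0 d, which gives 47.3% for the asked flask, below the ceiling.

6. Set beside it the forecast, which gives 39%, names north, and gives 48% after west; it starts from “Beta reaches about 37 % at 6 d”, so my line stands 8.3 points above it.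

7. Now read the result.

    reagent + second catalyst + intermediate → second catalyst + target (k = 77.0 M⁻² min⁻¹)
    starting material + free catalyst ⇌ free catalyst + intermediate (K = 2.40, k = 25.0 M⁻¹ min⁻¹)
    solid substrate ⇌ starting material, rate k3*(cs3 - [starting material]) while solid is left; crystals form when [starting material] > cs3 (solubility = 17.0 mM, k = 4.70 × 10⁻⁴ min⁻¹)
    2 free catalyst ⇌ resting dimer (K = 43000 M⁻¹, k = 360 M⁻¹ min⁻¹)

The flask gives 45.4%, the best change is north with a gain of 25 points, and after west the flask gives 46.0%, while 35% of the reagent in the unchanged flask is still there at 6.00 d. Between 3.00 d and 6.0 d the flask gains 0.0880 d⁻¹, against the pace of 0.0931 d⁻¹. Carry the pace to the neighbour flask read at 2.5 d: epsilon's line gives 14.7% there, and that flask holds 14.7% of target.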